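**Retrosynthetic overview**
1. The strategy rests on the outer dihydrobenzofuran (O1'–C2'–C3', fused to ring A). C2', the O–CH(4-hydroxyphenyl) carbon, is a benzylic ether carbon lying 1,5 to the ring-A benzylic carbon C3'. The C2'–C3' bond is therefore cut back to a carbene at C3' (an aryldiazoacetate on ring A) and a 4-methoxybenzyl ether on the neighbouring ring-A oxygen.
2. After that ring closure, the C3' ester is replaced by the 3,5-dimethoxyphenyl group (decarboxylative arylation, trans to the C2' aryl), and all eight methyl ethers are cleaved last.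
3. The seven-membered ring comes from Friedel–Crafts closure of a 2,4-dimethoxystilbene cation (C8) onto the 3,5-dimethoxyphenyl ring carried by C3 of the inner dihydrobenzofuran.
4. The inner dihydrobenzofuran is made on a simple ring A by the same pair of reactions (carbene C–H insertion, then decarboxylative arylation). Ring A comes from 3,5-dihydroxybenzyl alcohol through a symmetric 2,6-dibromide: one bromide becomes the diazoester arm of the inner ring, the other the arylacetate arm of the outer ring.
5. Order of ring formation: inner dihydrobenzofuran (step 6), seven-membered ring (step 14), outer dihydrobenzofuran (step 17).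

Key step: step 17

Labels: ring A is the central benzene ring. The inner dihydrobenzofuran is O1–C2(4-methoxyphenyl)–C3. C7 (CH2) and C8 (CH–aryl) are the other sp3 carbons of the seven-membered ring, and ring D is the dioxygenated benzene ring fused to it. The outer dihydrobenzofuran is O1'–C2'–C3'. The target is 2R,3R,8R,2'R,3'R.

Assumption 1: Rh2(S-PTTL)4, dirhodium tetrakis[N-phthaloyl-(S)-tert-leucinate], is taken to give the R configuration at the O–CH(aryl) carbon (cis 2R,3S ester), as with simple 2-(benzyloxy)phenyl diazoacetates. Step 6 tests this on simple material, and if the sense is the opposite, Rh2(R-PTTL)4 is used in steps 6 and 17 with no other change.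

Assumption 2: the acid-induced seven-membered ring closure is taken to place the 2,4-dimethoxyphenyl group on the outer, pseudo-equatorial side (8R), as in the known acid-induced closure of ε-viniferin-type stilbenes.

**Step 1**
Reactants: 1 3,5-dihydroxybenzyl alcohol; 2 4-methoxybenzyl chloride
Product: 3 [3,5-bis(4-methoxybenzyloxy)phenyl]methanol
Conditions: 2 (2.2 equiv in all), K2CO3 (3 equiv), n-Bu4NI (cat.), DMF, 60 °C
Reagents that add atoms: 4-methoxybenzyl chloride (second equivalent of 2), COc1ccc(CCl)cc1
Why: Double Williamson ether synthesis, one molecule of 2 per phenol; the phenoxides, far more acidic than the benzylic alcohol, are alkylated selectively and give the symmetric bis-ether.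

**Step 2**
Reactants: 3 [3,5-bis(4-methoxybenzyloxy)phenyl]methanol
Product: 4 [2,6-dibromo-3,5-bis(4-methoxybenzyloxy)phenyl]methanol
Conditions: 1,3-dibromo-5,5-dimethylhydantoin (1.0 equiv), MeCN, 0 °C to rt, dark
Reagents that add atoms: 1,3-dibromo-5,5-dimethylhydantoin, CC1(C)N(Br)C(=O)N(Br)C1=O
Why: Electrophilic aromatic bromination in which one molecule of the hydantoin delivers both bromine atoms; each position flanking the CH2OH group is para to one ether oxygen and ortho to the other and is less crowded than the position between the two ethers, and the mono-oxygenated benzyl rings are much less reactive, so the symmetric 2,6-dibromide should form.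

**Step 3**
Reactants: 4 [2,6-dibromo-3,5-bis(4-methoxybenzyloxy)phenyl]methanol
Product: 5 triisopropylsilyl ether of 4
Conditions: TIPSOTf, 2,6-lutidine, CH2Cl2, 0 °C
Reagents that add atoms: triisopropylsilyl trifluoromethanesulfonate, CC(C)[Si](OS(=O)(=O)C(F)(F)F)(C(C)C)C(C)C
Why: Silylation with a silyl triflate overcomes the crowding by the two bromines; the bulky, weakly basic triisopropylsilyl ether is chosen to resist silyl migration to an ortho aryllithium (step 4) and ylide formation with the carbene (step 6).

**Step 4**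
Reactants: 5 triisopropylsilyl ether of 4; 6 dimethyl oxalate
Product: 8 bromo aryl ketoester, via aryllithium 7 (not isolated)
Conditions: n-BuLi (1.0 equiv), THF, −78 °C; then cannulated into 6 (3 equiv), THF, −78 °C
Reagents that add atoms: none
Why: Bromine–lithium exchange on one of the two equivalent bromides (the aryllithium formed is not exchanged again), then acylation with excess oxalate, which stops at the ketoester because the tetrahedral adduct persists at −78 °C; this desymmetrises ring A and keeps the second bromide for the outer arm.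

**Step 5**
Reactants: 8 bromo aryl ketoester
Product: 10 bromo aryldiazoacetate, via tosylhydrazone 9 (not isolated)
Conditions: TsNHNH2, MeOH, 60 °C; evaporate; then DBU, CH2Cl2, rt
Reagents that add atoms: p-toluenesulfonyl hydrazide, Cc1ccc(cc1)S(=O)(=O)NN
Why: Hydrazone condensation followed by Bamford–Stevens-type elimination of p-toluenesulfinate with DBU gives the aryldiazoacetate without any need to tell two arylacetate arms apart.

**Step 6**
Reactants: 10 bromo aryldiazoacetate
Product: 11 cis (2R,3S) 5-bromo-2-(4-methoxyphenyl)dihydrobenzofuran-3-carboxylate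
Conditions: Rh2(S-PTTL)4 (1 mol%), toluene, −60 to −40 °C
Reagents that add atoms: none
Why: Dirhodium-carboxylate-catalysed intramolecular carbene C–H insertion of an aryldiazoacetate into a benzyl aryl ether: the carbene on the ring-A benzylic carbon inserts 1,5 into a benzylic C–H bond of the flanking 4-methoxybenzyl ether, the chiral ligands fix C2 as R, and the kinetic preference gives the cis ester (C3 S).

**Step 7**
Reactants: 11 cis bromo ester; 12 (2-tert-butoxy-2-oxoethyl)zinc bromide
Product: 13 cis (2R,3S) diester with a tert-butyl acetate arm at C5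
Conditions: Pd(dba)2 (5 mol%), Q-Phos [(C5Ph5)Fe(C5H4P(t-Bu)2)] (5 mol%), THF, 50 °C
Reagents that add atoms: none
Why: Palladium-catalysed α-arylation of a zinc ester enolate (Reformatsky-type Negishi coupling, zerovalent palladium with a bulky ferrocenyl phosphine for the doubly ortho-substituted bromide); the neutral zinc enolate tolerates the methyl ester and silyl ether, and the tert-butyl ester keeps the new arm distinct from the C3 methyl ester (any epimerisation at C3 is of no consequence).

**Step 8**
Reactants: 13 cis diester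
Product: 14 trans (2R,3R) dihydrobenzofuran-3-carboxylic acid
Conditions: LiOH·H2O, THF/MeOH/H2O, 40 °C; then 1 M HCl to pH 3–4, 0 °C
Reagents that add atoms: lithium hydroxide, [Li+].[OH-]
Why: Saponification; hydroxide cleaves the methyl ester while the tert-butyl ester is sterically protected, C3 equilibrates to the trans acid through the enolate (of no consequence), and C2 is safe because ring opening by β-elimination of the phenoxide would need a 5-endo alignment.

**Step 9**
Reactants: 14 trans acid; 15 1-bromo-3,5-dimethoxybenzene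
Product: 16 trans (2R,3R) 3-(3,5-dimethoxyphenyl)-2-(4-methoxyphenyl)dihydrobenzofuran
Conditions: Ir[dF(CF3)ppy]2(dtbbpy)PF6 (1 mol%), NiCl2·glyme (10 mol%), dtbbpy (15 mol%), Cs2CO3, DMF, blue LEDs, rt
Reagents that add atoms: none
Why: Nickel/photoredox decarboxylative arylation: the carboxylate is oxidised by the excited iridium photocatalyst, loss of CO2 gives the planar benzylic C3 radical, and the aryl–nickel bromide complex (divalent nickel) captures it and forms the C–C bond on the face away from the C2 aryl group, giving the trans 2R,3R product.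

**Step 10**
Reactants: 16 trans diaryl dihydrobenzofuran silyl ether
Product: 17 benzylic alcohol
Conditions: HF·pyridine, pyridine, THF, 0 °C to rt
Reagents that add atoms: none
Why: Fluoride-mediated desilylation under buffered, non-basic conditions, so that no alkoxide forms that could attack the neighbouring tert-butyl ester; the 4-methoxybenzyl ether and tert-butyl ester are stable to HF·pyridine.

**Step 11**
Reactants: 17 benzylic alcohol
Product: 18 aldehyde
Conditions: Dess–Martin periodinane, CH2Cl2, rt
Reagents that add atoms: none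
Why: Dess–Martin oxidation of the benzylic alcohol under neutral conditions, carried out promptly so that the hydroxy ester has no time to lactonise.

**Step 12**
Reactants: 19 2,4-dimethoxybenzyl alcohol
Product: 20 (2,4-dimethoxybenzyl)triphenylphosphonium bromide
Conditions: PPh3·HBr, MeCN, 80 °C
Reagents that add atoms: triphenylphosphine hydrobromide, Br.c1ccc(cc1)P(c1ccccc1)c1ccccc1
Why: The electron-rich benzylic alcohol is ionised by HBr and the cation is captured by triphenylphosphine (SN1 substitution), which avoids the unstable benzylic halide.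

**Step 13**
Reactants: 18 aldehyde; 20 (2,4-dimethoxybenzyl)triphenylphosphonium bromide
Product: 22 2,4-dimethoxystilbene, via phosphorus ylide 21 (not isolated)
Conditions: KOt-Bu (1.0 equiv relative to 20), THF, 0 °C; then 18, 0 °C to rt
Reagents that add atoms: none
Why: Wittig olefination; the semi-stabilised ylide is too weak a base to enolise the arylacetate and adds to the hindered aldehyde, and alkene geometry is of no consequence for step 14 (E isomer drawn).

**Step 14**
Reactants: 22 2,4-dimethoxystilbene
Product: 25 core phenol methyl ester, via cyclised tert-butyl ester 23 (not isolated), via hydroxy acid 24 (not isolated)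
Conditions: TFA (5 equiv), CH2Cl2, −20 °C; then PhSMe (10 equiv), TFA/CH2Cl2 1:3, 0 °C to rt; evaporate; then H2SO4 (cat.), MeOH, 40 °C
Reagents that add atoms: methanol, CO
Why: Protonation of the stilbene at the carbon next to ring A gives the 2,4-dimethoxybenzylic cation at C8, which an ortho carbon of the 3,5-dimethoxyphenyl ring on C3 attacks in a seven-membered Friedel–Crafts alkylation (the known acid-induced closure of ε-viniferin-type stilbenes), with the aryl group expected on the outer pseudo-equatorial side (8R); stronger acid then removes the 4-methoxybenzyl ether (cation trapped by thioanisole) and the tert-butyl ester, and Fischer esterification gives the methyl ester.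

**Step 15**
Reactants: 25 core phenol methyl ester; 2 4-methoxybenzyl chloride
Product: 26 core 4-methoxybenzyl ether methyl ester
Conditions: K2CO3, DMF, rt
Reagents that add atoms: none
Why: Williamson etherification of the phenol (K2CO3 does not enolise the arylacetate) restores the benzylic ether that the carbene will attack.

**Step 16**
Reactants: 26 core 4-methoxybenzyl ether methyl ester
Product: 27 core aryldiazoacetate
Conditions: p-ABSA, DBU, MeCN, 0 °C to rt
Reagents that add atoms: 4-acetamidobenzenesulfonyl azide, CC(=O)Nc1ccc(cc1)S(=O)(=O)N=[N+]=[N-]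
Why: Regitz diazo transfer; the DBU-generated arylacetate enolate attacks the sulfonyl azide and the sulfonamide is expelled.

**Step 17**
Reactants: 27 core aryldiazoacetate
Product: 28 pentacyclic cis (2'R,3'S) 2-aryl-dihydrobenzofuran-3-carboxylate
Conditions: Rh2(S-PTTL)4 (2 mol%), toluene, −60 to −30 °C
Reagents that add atoms: none
Why: Rh2(S-PTTL)4 (both rhodium atoms divalent) expels N2 from 27 to give a donor/acceptor rhodium carbene on the ring-A benzylic carbon, which inserts into one benzylic C–H bond of the neighbouring 4-methoxybenzyl ether through a three-centre, hydride-transfer-like transition state and so forms the C2'–C3' bond. The closest known reaction is the dirhodium-carboxylate-catalysed enantioselective intramolecular C–H insertion of aryldiazoacetates into benzyl aryl ethers, which gives cis 2-aryl-2,3-dihydrobenzofuran-3-carboxylates and is already used on this bond type in step 6. The outer ring is closed as a five-membered ring by 1,5 insertion (carbene carbon, two ring-A carbons, oxygen, benzylic carbon); the only other C–H bonds within reach are those of the ring CH2 (C7) on the other flank, and insertion there would give a four-membered ring and is not expected. C2' (R) is set by the chiral phthalimido-tert-leucinate ligands, which choose one of the two benzylic hydrogens in the same sense as in step 6, and C3' (S, cis) follows from the kinetically preferred transition state with ester and aryl group on the same side. The step needs site selectivity for the O–CH2–aryl bond, secured by the oxygen and the 4-methoxyphenyl ring both stabilising positive charge at that carbon, and catalyst control over the existing stereocentres, secured because these lie on the far side of ring A from the reacting centre. The cis ester centre is not critical, because it is erased in step 19.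

**Step 18**
Reactants: 28 pentacyclic cis ester
Product: 29 pentacyclic trans (2'R,3'R) acid
Conditions: LiOH·H2O, THF/MeOH/H2O, 45 °C; then 1 M HCl to pH 3–4, 0 °C
Reagents that add atoms: lithium hydroxide, [Li+].[OH-]
Why: Saponification of the hindered methyl ester; C3' equilibrates to the trans acid (of no consequence), C2' is untouched, and the methyl ethers and both ring ethers are stable to hydroxide.

**Step 19**
Reactants: 29 pentacyclic trans acid; 15 1-bromo-3,5-dimethoxybenzene
Product: 30 octamethyl ether of the target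
Conditions: Ir[dF(CF3)ppy]2(dtbbpy)PF6 (2 mol%), NiCl2·glyme (10 mol%), dtbbpy (15 mol%), Cs2CO3, DMF, blue LEDs, rt
Reagents that add atoms: none
Why: Nickel/photoredox decarboxylative arylation as in step 9; the planar benzylic C3' radical is arylated at nickel on the face away from the C2' aryl group, which gives the trans 2'R,3'R ring and completes the carbon skeleton.

**Step 20**
Reactants: 30 octamethyl ether of the target
Product: 31 CNP0154047.1
Conditions: BBr3 (20 equiv), CH2Cl2, −78 °C to rt; then MeOH/H2O, 0 °C
Reagents that add atoms: none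
Why: Lewis-acid cleavage of all eight aryl methyl ethers (bromide attacks the methyl group of each boron-bound ether); should a benzylic ring ether open reversibly, it recloses to the trans ring because C3 and C3' are fixed.

**Compound list**
1 | 3,5-dihydroxybenzyl alcohol | OCc1cc(O)cc(O)c1 | starting material
2 | 4-methoxybenzyl chloride | COc1ccc(CCl)cc1 | starting material
3 | [3,5-bis(4-methoxybenzyloxy)phenyl]methanol | OCc1cc(OCc2ccc(OC)cc2)cc(OCc2ccc(OC)cc2)c1 | intermediate
4 | [2,6-dibromo-3,5-bis(4-methoxybenzyloxy)phenyl]methanol | OCc1c(Br)c(OCc2ccc(OC)cc2)cc(OCc2ccc(OC)cc2)c1Br | intermediate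
5 | {[2,6-dibromo-3,5-bis(4-methoxybenzyloxy)benzyl]oxy}triisopropylsilane | CC(C)[Si](OCc1c(Br)c(OCc2ccc(OC)cc2)cc(OCc2ccc(OC)cc2)c1Br)(C(C)C)C(C)C | intermediate
6 | dimethyl oxalate | COC(=O)C(=O)OC | starting material
7 | [3-bromo-4,6-bis(4-methoxybenzyloxy)-2-(triisopropylsilyloxymethyl)phenyl]lithium | [Li]c1c(OCc2ccc(OC)cc2)cc(OCc2ccc(OC)cc2)c(Br)c1CO[Si](C(C)C)(C(C)C)C(C)C | intermediate
8 | methyl 2-[3-bromo-4,6-bis(4-methoxybenzyloxy)-2-(triisopropylsilyloxymethyl)phenyl]-2-oxoacetate | COC(=O)C(=O)c1c(OCc2ccc(OC)cc2)cc(OCc2ccc(OC)cc2)c(Br)c1CO[Si](C(C)C)(C(C)C)C(C)C | intermediate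
9 | p-toluenesulfonylhydrazone of 8 | COC(=O)C(=NNS(=O)(=O)c1ccc(C)cc1)c1c(OCc2ccc(OC)cc2)cc(OCc2ccc(OC)cc2)c(Br)c1CO[Si](C(C)C)(C(C)C)C(C)C | intermediate
10 | methyl 2-[3-bromo-4,6-bis(4-methoxybenzyloxy)-2-(triisopropylsilyloxymethyl)phenyl]-2-diazoacetate | COC(=O)C(=[N+]=[N-])c1c(OCc2ccc(OC)cc2)cc(OCc2ccc(OC)cc2)c(Br)c1CO[Si](C(C)C)(C(C)C)C(C)C | intermediate
11 | methyl (2R,3S)-5-bromo-6-(4-methoxybenzyloxy)-2-(4-methoxyphenyl)-4-(triisopropylsilyloxymethyl)-2,3-dihydrobenzofuran-3-carboxylate (cis) | COc1ccc([C@@H]2Oc3cc(OCc4ccc(OC)cc4)c(Br)c(CO[Si](C(C)C)(C(C)C)C(C)C)c3[C@@H]2C(=O)OC)cc1 | intermediate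
12 | (2-tert-butoxy-2-oxoethyl)zinc bromide | CC(C)(C)OC(=O)C[Zn]Br | starting material
13 | methyl (2R,3S)-5-(2-tert-butoxy-2-oxoethyl)-6-(4-methoxybenzyloxy)-2-(4-methoxyphenyl)-4-(triisopropylsilyloxymethyl)-2,3-dihydrobenzofuran-3-carboxylate (cis) | COc1ccc([C@@H]2Oc3cc(OCc4ccc(OC)cc4)c(CC(=O)OC(C)(C)C)c(CO[Si](C(C)C)(C(C)C)C(C)C)c3[C@@H]2C(=O)OC)cc1 | intermediate
14 | (2R,3R)-5-(2-tert-butoxy-2-oxoethyl)-6-(4-methoxybenzyloxy)-2-(4-methoxyphenyl)-4-(triisopropylsilyloxymethyl)-2,3-dihydrobenzofuran-3-carboxylic acid (trans) | COc1ccc([C@@H]2Oc3cc(OCc4ccc(OC)cc4)c(CC(=O)OC(C)(C)C)c(CO[Si](C(C)C)(C(C)C)C(C)C)c3[C@H]2C(=O)O)cc1 | intermediate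
15 | 1-bromo-3,5-dimethoxybenzene | COc1cc(Br)cc(OC)c1 | starting material
16 | tert-butyl 2-[(2R,3R)-3-(3,5-dimethoxyphenyl)-6-(4-methoxybenzyloxy)-2-(4-methoxyphenyl)-4-(triisopropylsilyloxymethyl)-2,3-dihydrobenzofuran-5-yl]acetate | COc1ccc([C@@H]2Oc3cc(OCc4ccc(OC)cc4)c(CC(=O)OC(C)(C)C)c(CO[Si](C(C)C)(C(C)C)C(C)C)c3[C@H]2c2cc(OC)cc(OC)c2)cc1 | intermediate
17 | tert-butyl 2-[(2R,3R)-3-(3,5-dimethoxyphenyl)-4-(hydroxymethyl)-6-(4-methoxybenzyloxy)-2-(4-methoxyphenyl)-2,3-dihydrobenzofuran-5-yl]acetate | COc1ccc([C@@H]2Oc3cc(OCc4ccc(OC)cc4)c(CC(=O)OC(C)(C)C)c(CO)c3[C@H]2c2cc(OC)cc(OC)c2)cc1 | intermediate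
18 | tert-butyl 2-[(2R,3R)-3-(3,5-dimethoxyphenyl)-4-formyl-6-(4-methoxybenzyloxy)-2-(4-methoxyphenyl)-2,3-dihydrobenzofuran-5-yl]acetate | COc1ccc([C@@H]2Oc3cc(OCc4ccc(OC)cc4)c(CC(=O)OC(C)(C)C)c(C=O)c3[C@H]2c2cc(OC)cc(OC)c2)cc1 | intermediate
19 | 2,4-dimethoxybenzyl alcohol | COc1ccc(CO)c(OC)c1 | starting material
20 | (2,4-dimethoxybenzyl)triphenylphosphonium bromide | COc1ccc(C[P+](c2ccccc2)(c2ccccc2)c2ccccc2)c(OC)c1.[Br-] | intermediate
21 | (2,4-dimethoxybenzylidene)triphenylphosphorane | COc1ccc(C=P(c2ccccc2)(c2ccccc2)c2ccccc2)c(OC)c1 | intermediate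
22 | tert-butyl 2-[(2R,3R)-4-[(E)-2-(2,4-dimethoxyphenyl)vinyl]-3-(3,5-dimethoxyphenyl)-6-(4-methoxybenzyloxy)-2-(4-methoxyphenyl)-2,3-dihydrobenzofuran-5-yl]acetate | COc1ccc([C@@H]2Oc3cc(OCc4ccc(OC)cc4)c(CC(=O)OC(C)(C)C)c(/C=C/c4ccc(OC)cc4OC)c3[C@H]2c2cc(OC)cc(OC)c2)cc1 | intermediate
23 | seven-membered-ring core (2R,3R,8R) with tert-butyl arylacetate and 4-methoxybenzyl ether on ring A | CC(C)(C)OC(=O)Cc1c(OCc2ccc(OC)cc2)cc2c3c1C[C@H](c1ccc(OC)cc1OC)c1c(OC)cc(OC)cc1[C@H]3[C@H](c1ccc(OC)cc1)O2 | intermediate
24 | seven-membered-ring core (2R,3R,8R) with arylacetic acid and free phenol on ring A | OC(=O)Cc1c(O)cc2c3c1C[C@H](c1ccc(OC)cc1OC)c1c(OC)cc(OC)cc1[C@H]3[C@H](c1ccc(OC)cc1)O2 | intermediate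
25 | seven-membered-ring core (2R,3R,8R) with methyl arylacetate and free phenol on ring A | COC(=O)Cc1c(O)cc2c3c1C[C@H](c1ccc(OC)cc1OC)c1c(OC)cc(OC)cc1[C@H]3[C@H](c1ccc(OC)cc1)O2 | intermediate
26 | seven-membered-ring core (2R,3R,8R) with methyl arylacetate and 4-methoxybenzyl ether on ring A | COC(=O)Cc1c(OCc2ccc(OC)cc2)cc2c3c1C[C@H](c1ccc(OC)cc1OC)c1c(OC)cc(OC)cc1[C@H]3[C@H](c1ccc(OC)cc1)O2 | intermediate
27 | seven-membered-ring core (2R,3R,8R) with methyl aryldiazoacetate and ortho 4-methoxybenzyl ether on ring A | COC(=O)C(=[N+]=[N-])c1c(OCc2ccc(OC)cc2)cc2c3c1C[C@H](c1ccc(OC)cc1OC)c1c(OC)cc(OC)cc1[C@H]3[C@H](c1ccc(OC)cc1)O2 | intermediate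
28 | pentacyclic methyl ester, outer ring cis (2'R,3'S), core 2R,3R,8R | COc1ccc([C@@H]2Oc3cc4c5c(c3[C@@H]2C(=O)OC)C[C@H](c2ccc(OC)cc2OC)c2c(OC)cc(OC)cc2[C@H]5[C@H](c2ccc(OC)cc2)O4)cc1 | intermediate
29 | pentacyclic carboxylic acid, outer ring trans (2'R,3'R), core 2R,3R,8R | COc1ccc([C@@H]2Oc3cc4c5c(c3[C@H]2C(=O)O)C[C@H](c2ccc(OC)cc2OC)c2c(OC)cc(OC)cc2[C@H]5[C@H](c2ccc(OC)cc2)O4)cc1 | intermediate
30 | octamethyl ether of the target (2R,3R,8R,2'R,3'R) | COc1ccc([C@@H]2Oc3cc4c5c(c3[C@H]2c2cc(OC)cc(OC)c2)C[C@H](c2ccc(OC)cc2OC)c2c(OC)cc(OC)cc2[C@H]5[C@H](c2ccc(OC)cc2)O4)cc1 | intermediate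
31 | CNP0154047.1 (2R,3R,8R,2'R,3'R) | Oc1ccc([C@@H]2Oc3cc4c5c(c3[C@H]2c2cc(O)cc(O)c2)C[C@H](c2ccc(O)cc2O)c2c(O)cc(O)cc2[C@H]5[C@H](c2ccc(O)cc2)O4)cc1 | target

**Step count**
Total: 20 steps. Longest linear sequence: 19 steps (steps 1–11 and 13–20); step 12 is a one-step side branch.

**Steps most likely to fail**

Step 17. The carbene may dimerise or attack the electron-rich rings instead of inserting, and facial control may be lost if catalyst and core are mismatched. The fallback closes the outer ring by an ionic route that starts from 26 and returns at 29. The lithium enolate of 26 (LDA, THF, −78 °C) is added to 4-methoxybenzaldehyde (aldol addition) to give the β-hydroxy ester F1 as a mixture at the two new centres. TFA with thioanisole in CH2Cl2 at 0 °C removes the 4-methoxybenzyl ether and ionises the 4-methoxybenzylic alcohol, and the freed phenol captures the cation to close the five-membered ring under thermodynamic control. This should give the trans 2'R,3'R methyl ester F2 and its trans 2'S,3'S diastereomer F3, which differ in their relation to the fixed core and are separated by chromatography. Saponification of F2 under the conditions of step 18 gives 29.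

Step 14. Ring closure and deprotection share one flask, so the benzylic cation may be intercepted, the released 4-methoxybenzyl cation may alkylate the electron-rich rings, or closure may occur from the wrong face. The fallback separates the events, starting from 22 and returning at 25. Epoxidation of 22 with dimethyldioxirane (acetone, −20 °C) gives the stilbene epoxide F4. BF3·OEt2 in CH2Cl2 at −78 °C opens it to the same C8 cation, and ring D closes the seven-membered ring (Friedel–Crafts alkylation by an epoxide) to give the C7 alcohol F5 with the 4-methoxybenzyl ether and tert-butyl ester intact. Barton–McCombie deoxygenation follows under conditions that leave the arylacetate unenolised: O-phenyl chlorothionoformate, pyridine and DMAP in CH2Cl2 give the O-phenyl thionocarbonate F6, and n-Bu3SnH with AIBN in toluene at 80 °C gives 23. Compound 23 is then deprotected and esterified in a separate operation (TFA/thioanisole, then H2SO4/MeOH) to give 25.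

Step 19. On this crowded, oxidisable polyarene the benzylic radical may be reduced or dimerise before nickel captures it, or the photocatalyst may oxidise the electron-rich rings. The fallback generates the radical reductively and without light, starting from 29 and returning at 30. Acid 29 is converted with N-hydroxyphthalimide, DIC and DMAP (CH2Cl2, rt) into the redox-active ester F7. This is coupled with 1-iodo-3,5-dimethoxybenzene under NiBr2·glyme, dtbbpy and zinc powder in DMA at rt (decarboxylative cross-electrophile coupling of a redox-active ester) to give 30.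

**Further compounds**
F1 | step 17 | methyl 3-hydroxy-3-(4-methoxyphenyl)-2-aryl-propanoate from 26 (aryl = ring A of the core with its 4-methoxybenzyl ether; new centres unassigned) | COC(=O)C(C(O)c1ccc(OC)cc1)c1c(OCc2ccc(OC)cc2)cc2c3c1C[C@H](c1ccc(OC)cc1OC)c1c(OC)cc(OC)cc1[C@H]3[C@H](c1ccc(OC)cc1)O2
F2 | step 17 | pentacyclic methyl ester, outer ring trans (2'R,3'R) | COc1ccc([C@@H]2Oc3cc4c5c(c3[C@H]2C(=O)OC)C[C@H](c2ccc(OC)cc2OC)c2c(OC)cc(OC)cc2[C@H]5[C@H](c2ccc(OC)cc2)O4)cc1
F3 | step 17 | pentacyclic methyl ester, outer ring trans (2'S,3'S) | COc1ccc([C@H]2Oc3cc4c5c(c3[C@@H]2C(=O)OC)C[C@H](c2ccc(OC)cc2OC)c2c(OC)cc(OC)cc2[C@H]5[C@H](c2ccc(OC)cc2)O4)cc1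
F4 | step 14 | epoxide of stilbene 22 (epoxide centres unassigned) | COc1ccc([C@@H]2Oc3cc(OCc4ccc(OC)cc4)c(CC(=O)OC(C)(C)C)c(C4OC4c4ccc(OC)cc4OC)c3[C@H]2c2cc(OC)cc(OC)c2)cc1
F5 | step 14 | C7-hydroxy derivative of 23 (C7 centre unassigned) | CC(C)(C)OC(=O)Cc1c(OCc2ccc(OC)cc2)cc2c3c1C(O)[C@H](c1ccc(OC)cc1OC)c1c(OC)cc(OC)cc1[C@H]3[C@H](c1ccc(OC)cc1)O2
F6 | step 14 | O-phenyl thionocarbonate of F5 | CC(C)(C)OC(=O)Cc1c(OCc2ccc(OC)cc2)cc2c3c1C(OC(=S)Oc1ccccc1)[C@H](c1ccc(OC)cc1OC)c1c(OC)cc(OC)cc1[C@H]3[C@H](c1ccc(OC)cc1)O2
F7 | step 19 | N-hydroxyphthalimide ester of 29 | COc1ccc([C@@H]2Oc3cc4c5c(c3[C@H]2C(=O)ON6C(=O)c7ccccc7C6=O)C[C@H](c2ccc(OC)cc2OC)c2c(OC)cc(OC)cc2[C@H]5[C@H](c2ccc(OC)cc2)O4)cc1
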